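**Retrosynthetic overview** (isochromene numbering: C1 lactone C=O, O2, C3, C4, C4a, C5 quaternary, C6 ketone, C7, C8 enol, C8a)
- Carbocycle last: the enolised cyclohexenedione ring is closed by a Dieckmann (intramolecular Claisen) attack of the ethyl-ketone enolate (C7) on a pyranone-3-carboxylate (C8).
- Pyranone ring first, in the key step: intermolecular Michael addition of dimethyl malonate to the β-carbon (future C4a) of a chiral alkynone, then lactonisation. This forms the C8a–C4a bond and brings in C1, C8a and C8.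
- The alkynone comes from an α-quaternary ester: ester → aldehyde → terminal alkyne → acetylation; the carbinol becomes the C6 ketone.
- The C5 quaternary stereocentre is set by two successive Fráter–Seebach alkylations (MeI, then farnesyl bromide) of methyl (R)-3-hydroxypentanoate, made by Noyori hydrogenation of methyl 3-oxopentanoate.

Assumption: "farnesyl" means (2E,6E)-3,7,11-trimethyldodeca-2,6,10-trien-1-yl; the target is taken as the (5S) 8-hydroxy enol tautomer of the given SMILES; lithium or sodium enolates and acetylides count as the reacting form of the numbered compound they derive from.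

**Route**

Step 1
Reactants: 1 methyl 3-oxopentanoate
Product: 2 methyl (3R)-3-hydroxypentanoate
Conditions: H2 (50 atm), RuCl2[(R)-BINAP] (0.1 mol %), MeOH, 50 °C
Reagents that add atoms: none
Why: Noyori asymmetric hydrogenation of a β-keto ester, in which the substrate chelated to the (R)-BINAP complex of divalent ruthenium is reduced from one face to give the (R)-alcohol in ≥98% ee.

Step 2
Reactants: 2 methyl (3R)-3-hydroxypentanoate
Product: 3 methyl (2R,3R)-3-hydroxy-2-methylpentanoate
Conditions: LiN(i-Pr)2 (2.2 equiv), THF, −78 → −20 °C; MeI (1.5 equiv), DMPU, −78 → 0 °C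
Reagents that add atoms: iodomethane, CI
Why: Fráter–Seebach alkylation, in which the lithium-chelated alkoxide–enolate dianion is methylated on the face opposite the C3 ethyl group to give the anti (2R,3R) product (dr typically ≥95:5).

Step 3
Reactants: 4 (2E,6E)-farnesol
Product: 5 (2E,6E)-farnesyl bromide
Conditions: PBr3 (0.4 equiv), Et2O, −10 → 0 °C
Reagents that add atoms: phosphorus tribromide, BrP(Br)Br
Why: SN2 displacement of the primary allylic phosphite ester by bromide at low temperature, which gives the primary bromide without allylic transposition or loss of E geometry.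

Step 4
Reactants: 3 methyl (2R,3R)-3-hydroxy-2-methylpentanoate; 5 (2E,6E)-farnesyl bromide
Product: 6 methyl (2R,3R)-2-farnesyl-3-hydroxy-2-methylpentanoate
Conditions: LiN(i-Pr)2 (2.3 equiv), THF, −78 → −10 °C; 5 (1.3 equiv), DMPU, −78 → 0 °C; chromatography
Reagents that add atoms: none
Why: Second Fráter–Seebach alkylation, in which the chelated tetrasubstituted enolate is again attacked anti to the C3 ethyl group, so farnesyl takes the face methyl took in step 2 and the quaternary centre is set as (2R), the arrangement that becomes (5S) in the target.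

Step 5
Reactants: 6 methyl (2R,3R)-2-farnesyl-3-hydroxy-2-methylpentanoate
Product: 7 methyl (2R,3R)-2-farnesyl-2-methyl-3-(triethylsilyloxy)pentanoate
Conditions: TESOTf (1.5 equiv), 2,6-lutidine (3 equiv), CH2Cl2, −78 → 0 °C
Reagents that add atoms: triethylsilyl trifluoromethanesulfonate, CC[Si](CC)(CC)OS(=O)(=O)C(F)(F)F
Why: Silyl triflate silylation of a hindered secondary alcohol under non-nucleophilic base, which masks the carbinol (retro-aldol prone as its alkoxide) for the steps that follow.

Step 6
Reactants: 7 methyl (2R,3R)-2-farnesyl-2-methyl-3-(triethylsilyloxy)pentanoate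
Product: 8 (2S,3R)-2-farnesyl-2-methyl-3-(triethylsilyloxy)pentan-1-ol
Conditions: i-Bu2AlH (3.0 equiv), CH2Cl2, −78 → 0 °C; aq. potassium sodium tartrate work-up
Reagents that add atoms: none
Why: Hydride reduction of the ester to the primary alcohol, which is more dependable for a neopentyl ester than stopping at the aldehyde, and the change of descriptor at C2 is only a CIP priority change.

Step 7
Reactants: 8 (2S,3R)-2-farnesyl-2-methyl-3-(triethylsilyloxy)pentan-1-ol
Product: 9 (2R,3R)-2-farnesyl-2-methyl-3-(triethylsilyloxy)pentanal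
Conditions: Dess–Martin periodinane (1.5 equiv), pyridine, CH2Cl2, 0 °C → rt
Reagents that add atoms: none
Why: Dess–Martin oxidation under buffered, near-neutral conditions gives the non-enolisable α-quaternary aldehyde without touching the silyl ether or the trisubstituted alkenes.

Step 8
Reactants: 9 (2R,3R)-2-farnesyl-2-methyl-3-(triethylsilyloxy)pentanal
Product: 10 (3S,4R)-3-farnesyl-3-methyl-4-(triethylsilyloxy)hex-1-yne
Conditions: dimethyl (1-diazo-2-oxopropyl)phosphonate (2 equiv), K2CO3 (3 equiv), MeOH, 0 °C → rt, 24 h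
Reagents that add atoms: dimethyl (1-diazo-2-oxopropyl)phosphonate, COP(=O)(OC)C(=[N+]=[N-])C(C)=O
Why: Ohira–Bestmann (Seyferth–Gilbert) homologation converts the aldehyde into the terminal alkyne by one carbon, and the aldehyde has no α-hydrogen so nothing can epimerise.

Step 9
Reactants: 10 (3S,4R)-3-farnesyl-3-methyl-4-(triethylsilyloxy)hex-1-yne
Product: 11 (5S,6R)-5-farnesyl-5-methyl-6-(triethylsilyloxy)oct-3-yn-2-one
Conditions: n-BuLi (1.1 equiv), THF, −78 °C; N-methoxy-N-methylacetamide (1.5 equiv), −78 → 0 °C; aq. NH4Cl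
Reagents that add atoms: N-methoxy-N-methylacetamide, CC(=O)N(C)OC
Why: Acylation of the lithium acetylide with a Weinreb amide stops at the ketone because the chelated tetrahedral adduct survives until work-up, giving the methyl alkynone.

Step 10
Reactants: 11 (5S,6R)-5-farnesyl-5-methyl-6-(triethylsilyloxy)oct-3-yn-2-one
Product: 12 (5S,6R)-5-farnesyl-6-hydroxy-5-methyloct-3-yn-2-one
Conditions: HF·pyridine, pyridine, THF, 0 °C → rt
Reagents that add atoms: none
Why: Fluoride desilylation under buffered acidic conditions frees the alcohol without forming an alkoxide, which could fragment the alkynone by a retro-aldol-type path.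

Step 11
Reactants: 12 (5S,6R)-5-farnesyl-6-hydroxy-5-methyloct-3-yn-2-one
Product: 13 (5S)-5-farnesyl-5-methyloct-3-yne-2,6-dione
Conditions: Dess–Martin periodinane (1.5 equiv), pyridine, CH2Cl2, 0 °C → rt
Reagents that add atoms: none
Why: Dess–Martin oxidation of the secondary alcohol installs the C6 ketone and removes the auxiliary carbinol stereocentre, leaving only the quaternary centre, which has no α-hydrogen.

Step 12
Reactants: 13 (5S)-5-farnesyl-5-methyloct-3-yne-2,6-dione; 14 dimethyl malonate
Product: 16 methyl 4-[(2S)-2-farnesyl-3-oxopentan-2-yl]-6-methyl-2-oxo-2H-pyran-3-carboxylate, via Michael adduct 15 (not isolated)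
Conditions: 14 (2.0 equiv), NaH (1.05 equiv), THF, 0 °C; then 13, 23 → 60 °C; aq. NH4Cl
Reagents that add atoms: none
Why: Intermolecular Michael addition of sodium dimethyl malonate to the β-carbon of the alkynone forms the C8a–C4a bond, and the dienolate of the adduct then lactonises through its enolate oxygen onto one ester to give the 2-pyranone, while excess malonate buffers the methoxide released.

Step 13
Reactants: 16 methyl 4-[(2S)-2-farnesyl-3-oxopentan-2-yl]-6-methyl-2-oxo-2H-pyran-3-carboxylate
Product: 17 (5S)-5-farnesyl-8-hydroxy-3,5,7-trimethyl-1H-isochromene-1,6(5H)-dione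
Conditions: LiN(SiMe3)2 (2.5 equiv), THF, −78 → 0 °C; 1 M HCl, 0 °C
Reagents that add atoms: none
Why: Dieckmann (intramolecular Claisen) condensation of the ethyl-ketone enolate onto the neighbouring pyranone ester closes the six-membered carbocycle, driven by formation of the stabilised enolate of the product, and the quaternary stereocentre cannot epimerise.

**Compound list**
1 | methyl 3-oxopentanoate | CCC(=O)CC(=O)OC | starting material
2 | methyl (3R)-3-hydroxypentanoate | CC[C@@H](O)CC(=O)OC | intermediate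
3 | methyl (2R,3R)-3-hydroxy-2-methylpentanoate | CC[C@@H](O)[C@@H](C)C(=O)OC | intermediate
4 | (2E,6E)-farnesol | CC(C)=CCC/C(C)=C/CC/C(C)=C/CO | starting material
5 | (2E,6E)-farnesyl bromide | CC(C)=CCC/C(C)=C/CC/C(C)=C/CBr | intermediate
6 | methyl (2R,3R)-2-farnesyl-3-hydroxy-2-methylpentanoate | CC(C)=CCC/C(C)=C/CC/C(C)=C/C[C@](C)([C@H](O)CC)C(=O)OC | intermediate
7 | methyl (2R,3R)-2-farnesyl-2-methyl-3-(triethylsilyloxy)pentanoate | CC(C)=CCC/C(C)=C/CC/C(C)=C/C[C@](C)([C@H](O[Si](CC)(CC)CC)CC)C(=O)OC | intermediate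
8 | (2S,3R)-2-farnesyl-2-methyl-3-(triethylsilyloxy)pentan-1-ol | CC(C)=CCC/C(C)=C/CC/C(C)=C/C[C@](C)([C@H](O[Si](CC)(CC)CC)CC)CO | intermediate
9 | (2R,3R)-2-farnesyl-2-methyl-3-(triethylsilyloxy)pentanal | CC(C)=CCC/C(C)=C/CC/C(C)=C/C[C@](C)([C@H](O[Si](CC)(CC)CC)CC)C=O | intermediate
10 | (3S,4R)-3-farnesyl-3-methyl-4-(triethylsilyloxy)hex-1-yne | CC(C)=CCC/C(C)=C/CC/C(C)=C/C[C@](C)([C@H](O[Si](CC)(CC)CC)CC)C#C | intermediate
11 | (5S,6R)-5-farnesyl-5-methyl-6-(triethylsilyloxy)oct-3-yn-2-one | CC(C)=CCC/C(C)=C/CC/C(C)=C/C[C@](C)([C@H](O[Si](CC)(CC)CC)CC)C#CC(C)=O | intermediate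
12 | (5S,6R)-5-farnesyl-6-hydroxy-5-methyloct-3-yn-2-one | CC(C)=CCC/C(C)=C/CC/C(C)=C/C[C@](C)([C@H](O)CC)C#CC(C)=O | intermediate
13 | (5S)-5-farnesyl-5-methyloct-3-yne-2,6-dione | CC(C)=CCC/C(C)=C/CC/C(C)=C/C[C@](C)(C(=O)CC)C#CC(C)=O | intermediate
14 | dimethyl malonate | COC(=O)CC(=O)OC | starting material
15 | dimethyl 2-[(3E,5S)-5-farnesyl-5-methyl-2,6-dioxooct-3-en-4-yl]malonate (Michael adduct) | CC(C)=CCC/C(C)=C/CC/C(C)=C/C[C@](C)(C(=O)CC)/C(=C/C(C)=O)C(C(=O)OC)C(=O)OC | intermediate
16 | methyl 4-[(2S)-2-farnesyl-3-oxopentan-2-yl]-6-methyl-2-oxo-2H-pyran-3-carboxylate | CC(C)=CCC/C(C)=C/CC/C(C)=C/C[C@](C)(C(=O)CC)c1cc(C)oc(=O)c1C(=O)OC | intermediate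
17 | (5S)-5-farnesyl-8-hydroxy-3,5,7-trimethyl-1H-isochromene-1,6(5H)-dione | CC(C)=CCC/C(C)=C/CC/C(C)=C/C[C@]1(C)C(=O)C(C)=C(O)c2c1cc(C)oc2=O | target

**Totals**
Total step count: 13. Longest linear sequence: 12 steps (steps 1, 2, 4 to 13, from 1 to 17); step 3 is a one-step side branch.

**Three steps most likely to fail**

Step 12 (malonate Michael addition at an alkyne carbon next to the quaternary centre; the alkynone is also sensitive to nucleophilic cleavage). The fallback sets out from 13 and comes back at 17. Methyl cyanoacetate (NaH, THF) replaces 14; the small nitrile lowers the strain next to the quaternary carbon, and lactonisation gives 4-[(2S)-2-farnesyl-3-oxopentan-2-yl]-6-methyl-2-oxo-2H-pyran-3-carbonitrile F4. The carbocycle is then closed by a Thorpe-type addition of the ketone enolate to the nitrile (LiN(SiMe3)2, THF, −78 → 0 °C) to give the enaminone (5S)-8-amino-5-farnesyl-3,5,7-trimethyl-1H-isochromene-1,6(5H)-dione F5. Mild hydrolysis (1 M HCl, THF, 40 °C) converts this to 17.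

Step 4 (alkylation of a hindered dianion to a quaternary centre; conversion and diastereoselectivity may be modest). The fallback sets out from 3 and comes back at 6. Compound 3 is saponified (LiOH, THF/H2O) to (2R,3R)-3-hydroxy-2-methylpentanoic acid F1. Acetalisation with pivalaldehyde (cat. TsOH, CH2Cl2, water removal), done before any polyene is present, gives the cis-dioxanone (2R,5R,6R)-2-tert-butyl-6-ethyl-5-methyl-1,3-dioxan-4-one F2. Its lithium enolate (LiN(i-Pr)2, THF, −78 °C) is alkylated by 5 on the ring face trans to the ethyl and tert-butyl groups to give (2R,5R,6R)-2-tert-butyl-6-ethyl-5-farnesyl-5-methyl-1,3-dioxan-4-one F3. NaOMe in MeOH at 0 °C opens the acetal to 6.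

Step 13 (Dieckmann closure competes with deprotonation of the pyranone methyl group and with base-induced cleavage next to the quaternary carbon). The fallback sets out from 13 and comes back at 17. Diphenyl malonate replaces 14 in the Michael addition and lactonisation, giving phenyl 4-[(2S)-2-farnesyl-3-oxopentan-2-yl]-6-methyl-2-oxo-2H-pyran-3-carboxylate F6. The aryl ester is reactive enough to be acylated by the ketone under soft enolisation (MgBr2·OEt2, i-Pr2NEt, CH2Cl2, rt), with no strong base, giving 17.

**Further compounds**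
F1 | step 4 | (2R,3R)-3-hydroxy-2-methylpentanoic acid | CC[C@@H](O)[C@@H](C)C(=O)O
F2 | step 4 | (2R,5R,6R)-2-tert-butyl-6-ethyl-5-methyl-1,3-dioxan-4-one | CC[C@H]1O[C@@H](C(C)(C)C)OC(=O)[C@@H]1C
F3 | step 4 | (2R,5R,6R)-2-tert-butyl-6-ethyl-5-farnesyl-5-methyl-1,3-dioxan-4-one | CC[C@H]1O[C@@H](C(C)(C)C)OC(=O)[C@]1(C)C/C=C(\C)CC/C=C(\C)CCC=C(C)C
F4 | step 12 | 4-[(2S)-2-farnesyl-3-oxopentan-2-yl]-6-methyl-2-oxo-2H-pyran-3-carbonitrile | CC(C)=CCC/C(C)=C/CC/C(C)=C/C[C@](C)(C(=O)CC)c1cc(C)oc(=O)c1C#N
F5 | step 12 | (5S)-8-amino-5-farnesyl-3,5,7-trimethyl-1H-isochromene-1,6(5H)-dione | CC(C)=CCC/C(C)=C/CC/C(C)=C/C[C@]1(C)C(=O)C(C)=C(N)c2c1cc(C)oc2=O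
F6 | step 13 | phenyl 4-[(2S)-2-farnesyl-3-oxopentan-2-yl]-6-methyl-2-oxo-2H-pyran-3-carboxylate | CC(C)=CCC/C(C)=C/CC/C(C)=C/C[C@](C)(C(=O)CC)c1cc(C)oc(=O)c1C(=O)Oc2ccccc2
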